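## Plan

Prostanoid numbering is used in the prose: C1 is the ester carbon, C8–C12 the ring, C13–C20 the octenyl chain.

1. Retrosynthetic cuts, in order: O12–Si and the three O–acetyl bonds; C5–O (SN2 opening of a 5,6-cis-epoxide) and C6–O (epoxidation of a 5Z-alkene); C7–C8 (aldol of a 2-chlorocyclopentenone with a C1–C7 Z-enal); C9–C10 and C10–C11 (excision of the chlorine-bearing carbon C10, leaving a cyclobutanone); C15–C16 and C12–C13 (alkyne alkylation, propargylation).
2. Enabling feature: in the ring C8–C9–C10–C11–C12, the unit C9(=O)–C10(Cl)=C11 is what the opening of a gem-dichlorocyclopropane fused onto a silyl enol ether leaves behind. Without C10, the atoms C8, C9, C11 and C12 form a 3,3-disubstituted cyclobutanone in which C8 and C11 are enantiotopic CH2 groups, so C12 becomes a stereocentre simply by choosing which CH2 is enolized.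
3. Forward: the four-membered ring is bought and the C12 substituents are added; one CH2 is enolized selectively; dichlorocarbene then expands the ring from four to five atoms, giving the only ring of the target with Cl and the C10=C11 bond in place. The C1–C7 chain is joined by aldol and oxygenated in place; alkyne semireduction and desilylation finish.
4. Stereochemistry: C12 from asymmetric deprotonation with a chiral lithium amide; C8 and C7 from the boron aldol (attack anti to the C12 carbon chain, chair transition state of the E-enolate gives 7,8-anti); C6 from A(1,3)-controlled, hydroxyl-directed epoxidation of the Z-allylic alcohol; C5 from SN2 inversion; the 14Z-alkene from Lindlar reduction.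

Key step: step 7

Assumption: the (R,R)-amide base is taken to remove the proton that leads to (S)-11 (if the sense of induction is opposite, the (S,S)-amide is used and nothing else changes); compound 1 is taken as a catalogue compound.

## Route

Step 1
Reactants: 1 3-[(tert-butyldimethylsilyl)oxy]cyclobutan-1-one; 2 3-bromoprop-1-yne (propargyl bromide)
Product: 4 3-[(tert-butyldimethylsilyl)oxy]-1-(prop-2-yn-1-yl)cyclobutan-1-ol (cis/trans mixture), via allenylzinc bromide 3 (not isolated)
Conditions: Zn dust, THF, 0 °C→rt; aq NH4Cl work-up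
Reagents that add atoms: none
Why: Barbier-type propargylation, in which the allenylzinc species adds by SE2′ to the strained ketone to give the homopropargylic tertiary alcohol; the cis/trans ratio is irrelevant because the silyloxy carbon later becomes the ketone.

Step 2
Reactants: 4 3-[(tert-butyldimethylsilyl)oxy]-1-(prop-2-yn-1-yl)cyclobutan-1-ol; 5 1-iodopentane
Product: 7 3-[(tert-butyldimethylsilyl)oxy]-1-(oct-2-yn-1-yl)cyclobutan-1-ol, via the dilithium alkoxide–acetylide 6 (not isolated)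
Conditions: n-BuLi (2.2 equiv), THF, −78→−20 °C; then 5, DMPU, −20 °C→rt
Reagents that add atoms: none
Why: Acetylide alkylation of the dianion with a primary iodide; the hindered tertiary lithium alkoxide should not be alkylated.

Step 3
Reactants: 7 3-[(tert-butyldimethylsilyl)oxy]-1-(oct-2-yn-1-yl)cyclobutan-1-ol
Product: 8 1-(oct-2-yn-1-yl)cyclobutane-1,3-diol
Conditions: TBAF, THF, 0 °C→rt
Reagents that add atoms: none
Why: Fluoride-induced cleavage of the secondary silyl ether (desilylation), which leaves the alkyne untouched.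

Step 4
Reactants: 8 1-(oct-2-yn-1-yl)cyclobutane-1,3-diol
Product: 9 3-hydroxy-3-(oct-2-yn-1-yl)cyclobutan-1-one
Conditions: Dess–Martin periodinane, NaHCO3, CH2Cl2, 0 °C→rt
Reagents that add atoms: none
Why: Dess–Martin oxidation of the only oxidizable (secondary) alcohol under buffered conditions that should spare the retro-aldol-prone 3-hydroxycyclobutanone.

Step 5
Reactants: 9 3-hydroxy-3-(oct-2-yn-1-yl)cyclobutan-1-one
Product: 10 3-(oct-2-yn-1-yl)-3-[(triethylsilyl)oxy]cyclobutan-1-one
Conditions: TESOTf, 2,6-lutidine, CH2Cl2, −78 °C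
Reagents that add atoms: triethylsilyl trifluoromethanesulfonate, CC[Si](CC)(CC)OS(=O)(=O)C(F)(F)F
Why: Silylation of a hindered tertiary alcohol with a silyl triflate and a non-nucleophilic base; the product is achiral, with a mirror plane through C9 and C12.

Step 6
Reactants: 10 3-(oct-2-yn-1-yl)-3-[(triethylsilyl)oxy]cyclobutan-1-one
Product: 11 (3S)-3-(oct-2-yn-1-yl)-3-[(triethylsilyl)oxy]-1-[(trimethylsilyl)oxy]cyclobut-1-ene
Conditions: (R,R)-bis(1-phenylethyl)amine, n-BuLi, THF, −78 °C; TMSCl then 10, −100 °C (in situ quench); cold work-up, used at once below 0 °C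
Reagents that add atoms: chlorotrimethylsilane, C[Si](C)(C)Cl
Why: Asymmetric deprotonation of a prochiral cyclobutanone by a C2-symmetric chiral lithium amide with internal silyl quench; choosing one of the two enantiotopic CH2 groups makes C12 a stereocentre (S), in situ trapping should outrun β-elimination of silanolate, and 11 is kept cold because 3-siloxycyclobutenes open thermally to dienes.

Step 7
Reactants: 11 (3S)-3-(oct-2-yn-1-yl)-3-[(triethylsilyl)oxy]-1-[(trimethylsilyl)oxy]cyclobut-1-ene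
Product: 13 (4S)-2-chloro-4-(oct-2-yn-1-yl)-4-[(triethylsilyl)oxy]cyclopent-2-en-1-one, via (3S)-5,5-dichloro-3-(oct-2-yn-1-yl)-3-[(triethylsilyl)oxy]-1-[(trimethylsilyl)oxy]bicyclo[2.1.0]pentane 12 (not isolated)
Conditions: CHCl3, KOtBu (added slowly), pentane, −40 °C→rt
Reagents that add atoms: chloroform, ClC(Cl)Cl
Why: Dichlorocarbene from α-elimination of chloroform adds to the electron-rich siloxy-alkene C9=C11 of 11 in a [2+1] cheletropic step, giving the bicyclo[2.1.0]pentane 12; the alkyne is far less reactive. The three-membered ring of 12 then opens by the disrotatory two-electron cyclopropyl-to-allyl-cation electrocyclic process: the endo chloride leaves, the strained central C9–C11 bond breaks, and chloride removes Me3Si from the 1-siloxy-2-chloroallyl cation to give the 2-chloroenone. The ring C8–C9–C11–C12 thus becomes the five-membered ring with C10 inserted between C9 and C11; the only ring closure is the transient cyclopropane formed by carbene addition, and the five-membered ring arises by cleavage of the shared bond, not by a new closure. The closest known reaction type is the dihalocarbene ring enlargement of cyclic ketone silyl enol ethers to 2-halocycloalk-2-enones. No new stereocentre is formed and C12 is not touched; its configuration is the one fixed in step 6, because the carbon can only be inserted on the side carrying the enol double bond, and both faces of carbene addition converge on the same product. The step needs chemoselectivity for the enol ether over the alkyne and over the product enone, secured by the high nucleophilicity of the siloxy-alkene, the low temperature and slow addition of base to excess chloroform; regiochemistry is fixed by the enol ether.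

Step 8
Reactants: 14 (4-carboxybutyl)triphenylphosphonium bromide; 15 2-[(tert-butyldimethylsilyl)oxy]acetaldehyde
Product: 17 (5Z)-7-[(tert-butyldimethylsilyl)oxy]hept-5-enoic acid, via sodium 5-(triphenylphosphoranylidene)pentanoate 16 (not isolated)
Conditions: NaHMDS (2.1 equiv), THF, 0 °C; then 15, −78 °C→rt; cold dilute HCl to pH 4
Reagents that add atoms: none
Why: Wittig olefination with a non-stabilized ylide under lithium-free conditions, which should give the Z-alkene through the kinetically favoured cis-oxaphosphetane.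

Step 9
Reactants: 17 (5Z)-7-[(tert-butyldimethylsilyl)oxy]hept-5-enoic acid
Product: 18 methyl (5Z)-7-[(tert-butyldimethylsilyl)oxy]hept-5-enoate
Conditions: MeI, K2CO3, DMF, rt
Reagents that add atoms: iodomethane, CI
Why: O-alkylation of the carboxylate (esterification) under mild base that leaves the silyl ether and the Z-alkene unchanged.

Step 10
Reactants: 18 methyl (5Z)-7-[(tert-butyldimethylsilyl)oxy]hept-5-enoate
Product: 19 methyl (5Z)-7-hydroxyhept-5-enoate
Conditions: PPTS (cat.), MeOH, rt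
Reagents that add atoms: none
Why: Acid-catalysed methanolysis of a primary allylic silyl ether; the methyl ester is degenerate toward methanol.

Step 11
Reactants: 19 methyl (5Z)-7-hydroxyhept-5-enoate
Product: 20 methyl (5Z)-7-oxohept-5-enoate
Conditions: Dess–Martin periodinane, NaHCO3, CH2Cl2, 0 °C; used at once
Reagents that add atoms: none
Why: Dess–Martin oxidation of the allylic alcohol under buffered, non-nucleophilic conditions, which should preserve the labile Z-enal geometry.

Step 12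
Reactants: 13 (4S)-2-chloro-4-(oct-2-yn-1-yl)-4-[(triethylsilyl)oxy]cyclopent-2-en-1-one; 20 methyl (5Z)-7-oxohept-5-enoate
Product: 23 methyl (5Z,7S)-7-[(1R,5S)-3-chloro-2-oxo-5-(oct-2-yn-1-yl)-5-[(triethylsilyl)oxy]cyclopent-3-en-1-yl]-7-hydroxyhept-5-enoate, via the dicyclohexylboron dienolate of 13 21 (not isolated), via the O-dicyclohexylboryl aldolate of 23 22 (not isolated)
Conditions: c-Hex2BCl, Et3N, Et2O, −78→0 °C; 20, −78 °C; then MeOH, pH 7 buffer, 30% H2O2, 0 °C
Reagents that add atoms: none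
Why: Boron-mediated aldol addition: C8 is the only enolizable position and the cyclic enolate is necessarily E, so the chair Zimmerman–Traxler transition state should give the 7,8-anti adduct, while the aldehyde should approach the dienolate face anti to the C12 carbon chain (syn to the smaller O–Si substituent), placing the new chain cis to O12 and fixing C8 (R) and C7.

Step 13
Reactants: 23 methyl (5Z,7S)-7-[(1R,5S)-3-chloro-2-oxo-5-(oct-2-yn-1-yl)-5-[(triethylsilyl)oxy]cyclopent-3-en-1-yl]-7-hydroxyhept-5-enoate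
Product: 24 methyl 4-[(2R,3S)-3-{(R)-[(1R,5S)-3-chloro-2-oxo-5-(oct-2-yn-1-yl)-5-[(triethylsilyl)oxy]cyclopent-3-en-1-yl](hydroxy)methyl}oxiran-2-yl]butanoate
Conditions: mCPBA, CH2Cl2, 0 °C
Reagents that add atoms: 3-chloroperoxybenzoic acid, OOC(=O)c1cccc(Cl)c1
Why: Hydroxyl-directed Prilezhaev epoxidation of a Z-allylic alcohol: A(1,3) strain holds H-7 in the alkene plane, so the peracid, hydrogen-bonded to O7, attacks the face syn to OH and anti to the ring and should give the threo (6,7-syn) cis-epoxide, while the alkyne and the electron-poor chloroenone are inert.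

Step 14
Reactants: 24 methyl 4-[(2R,3S)-3-{(R)-[(1R,5S)-3-chloro-2-oxo-5-(oct-2-yn-1-yl)-5-[(triethylsilyl)oxy]cyclopent-3-en-1-yl](hydroxy)methyl}oxiran-2-yl]butanoate
Product: 25 methyl (5S,6S,7R)-5-acetoxy-7-[(1R,5S)-3-chloro-2-oxo-5-(oct-2-yn-1-yl)-5-[(triethylsilyl)oxy]cyclopent-3-en-1-yl]-6,7-dihydroxyheptanoate
Conditions: Ti(OiPr)4 (1.5 equiv), AcOH, CH2Cl2, 0 °C→rt; aq tartaric acid work-up
Reagents that add atoms: acetic acid, CC(=O)O
Why: Titanium(IV)-assisted opening of a 2,3-epoxy alcohol at the carbon distal to the carbinol (here C5) by a carboxylic acid: SN2 inversion at C5 of the cis-epoxide should give the 5,6-syn relationship while C6 keeps its oxygen and configuration.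

Step 15
Reactants: 25 methyl (5S,6S,7R)-5-acetoxy-7-[(1R,5S)-3-chloro-2-oxo-5-(oct-2-yn-1-yl)-5-[(triethylsilyl)oxy]cyclopent-3-en-1-yl]-6,7-dihydroxyheptanoate
Product: 26 methyl (5S,6R,7R)-5,6,7-triacetoxy-7-[(1R,5S)-3-chloro-2-oxo-5-(oct-2-yn-1-yl)-5-[(triethylsilyl)oxy]cyclopent-3-en-1-yl]heptanoate
Conditions: Ac2O, pyridine, CH2Cl2, 0 °C→rt (no DMAP)
Reagents that add atoms: acetic anhydride, CC(=O)OC(C)=O
Why: Acylation of the two secondary alcohols under weak base, chosen to avoid E1cB loss of the C7 acetate; any acetyl migration in 25 is harmless because all three oxygens end as acetates.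

Step 16
Reactants: 26 methyl (5S,6R,7R)-5,6,7-triacetoxy-7-[(1R,5S)-3-chloro-2-oxo-5-(oct-2-yn-1-yl)-5-[(triethylsilyl)oxy]cyclopent-3-en-1-yl]heptanoate
Product: 27 methyl (5S,6R,7R)-5,6,7-triacetoxy-7-[(1R,5S)-3-chloro-5-[(2Z)-oct-2-en-1-yl]-2-oxo-5-[(triethylsilyl)oxy]cyclopent-3-en-1-yl]heptanoate
Conditions: H2 (1 atm), Lindlar catalyst, quinoline, EtOAc, rt
Reagents that add atoms: none
Why: Lindlar semihydrogenation delivers H2 syn to the only alkyne to give the 14Z-alkene; the poisoned catalyst should leave the hindered, electron-poor chloroenone and its C–Cl bond alone.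

Step 17
Reactants: 27 methyl (5S,6R,7R)-5,6,7-triacetoxy-7-[(1R,5S)-3-chloro-5-[(2Z)-oct-2-en-1-yl]-2-oxo-5-[(triethylsilyl)oxy]cyclopent-3-en-1-yl]heptanoate
Product: 28 punaglandin 2, methyl (5S,6R,7R)-5,6,7-triacetoxy-7-[(1R,5S)-3-chloro-5-hydroxy-5-[(2Z)-oct-2-en-1-yl]-2-oxocyclopent-3-en-1-yl]heptanoate
Conditions: HF·pyridine, pyridine, THF, 0 °C→rt
Reagents that add atoms: none
Why: Fluoride cleavage of the tertiary triethylsilyl ether under buffered, weakly acidic conditions that should avoid base-induced elimination of the β-acetoxy ketone and retro-aldol opening.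

## Compound list

1 | 3-[(tert-butyldimethylsilyl)oxy]cyclobutan-1-one | CC(C)(C)[Si](C)(C)OC1CC(=O)C1 | starting material
2 | 3-bromoprop-1-yne (propargyl bromide) | C#CCBr | starting material
3 | propa-1,2-dien-1-ylzinc bromide (allenylzinc bromide; not isolated) | C=C=C[Zn]Br | intermediate
4 | 3-[(tert-butyldimethylsilyl)oxy]-1-(prop-2-yn-1-yl)cyclobutan-1-ol (cis/trans mixture) | C#CCC1(O)CC(O[Si](C)(C)C(C)(C)C)C1 | intermediate
5 | 1-iodopentane | CCCCCI | starting material
6 | dilithium salt of 4 (lithium alkoxide and lithium acetylide; not isolated) | [Li]C#CCC1(O[Li])CC(O[Si](C)(C)C(C)(C)C)C1 | intermediate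
7 | 3-[(tert-butyldimethylsilyl)oxy]-1-(oct-2-yn-1-yl)cyclobutan-1-ol (cis/trans mixture) | CCCCCC#CCC1(O)CC(O[Si](C)(C)C(C)(C)C)C1 | intermediate
8 | 1-(oct-2-yn-1-yl)cyclobutane-1,3-diol (cis/trans mixture) | CCCCCC#CCC1(O)CC(O)C1 | intermediate
9 | 3-hydroxy-3-(oct-2-yn-1-yl)cyclobutan-1-one | CCCCCC#CCC1(O)CC(=O)C1 | intermediate
10 | 3-(oct-2-yn-1-yl)-3-[(triethylsilyl)oxy]cyclobutan-1-one (achiral) | CCCCCC#CCC1(O[Si](CC)(CC)CC)CC(=O)C1 | intermediate
11 | (3S)-3-(oct-2-yn-1-yl)-3-[(triethylsilyl)oxy]-1-[(trimethylsilyl)oxy]cyclobut-1-ene | CCCCCC#CC[C@@]1(O[Si](CC)(CC)CC)C=C(O[Si](C)(C)C)C1 | intermediate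
12 | (3S)-5,5-dichloro-3-(oct-2-yn-1-yl)-3-[(triethylsilyl)oxy]-1-[(trimethylsilyl)oxy]bicyclo[2.1.0]pentane (cis-fused, either face; not isolated) | CCCCCC#CC[C@@]1(O[Si](CC)(CC)CC)C2C(Cl)(Cl)C2(O[Si](C)(C)C)C1 | intermediate
13 | (4S)-2-chloro-4-(oct-2-yn-1-yl)-4-[(triethylsilyl)oxy]cyclopent-2-en-1-one | CCCCCC#CC[C@@]1(O[Si](CC)(CC)CC)C=C(Cl)C(=O)C1 | intermediate
14 | (4-carboxybutyl)triphenylphosphonium bromide | OC(=O)CCCC[P+](c1ccccc1)(c1ccccc1)c1ccccc1.[Br-] | starting material
15 | 2-[(tert-butyldimethylsilyl)oxy]acetaldehyde | CC(C)(C)[Si](C)(C)OCC=O | starting material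
16 | sodium 5-(triphenylphosphoranylidene)pentanoate (ylide; not isolated) | [Na+].[O-]C(=O)CCCC=P(c1ccccc1)(c1ccccc1)c1ccccc1 | intermediate
17 | (5Z)-7-[(tert-butyldimethylsilyl)oxy]hept-5-enoic acid | CC(C)(C)[Si](C)(C)OC/C=C\CCCC(=O)O | intermediate
18 | methyl (5Z)-7-[(tert-butyldimethylsilyl)oxy]hept-5-enoate | CC(C)(C)[Si](C)(C)OC/C=C\CCCC(=O)OC | intermediate
19 | methyl (5Z)-7-hydroxyhept-5-enoate | OC/C=C\CCCC(=O)OC | intermediate
20 | methyl (5Z)-7-oxohept-5-enoate | O=C/C=C\CCCC(=O)OC | intermediate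
21 | (5S)-3-chloro-5-(oct-2-yn-1-yl)-5-[(triethylsilyl)oxy]cyclopenta-1,3-dien-2-yl dicyclohexylborinate (boron dienolate of 13; not isolated) | CCCCCC#CC[C@@]1(O[Si](CC)(CC)CC)C=C(Cl)C(OB(C2CCCCC2)C2CCCCC2)=C1 | intermediate
22 | O-dicyclohexylboryl aldolate of 23 (not isolated) | CCCCCC#CC[C@@]1(O[Si](CC)(CC)CC)C=C(Cl)C(=O)[C@@H]1[C@@H](OB(C2CCCCC2)C2CCCCC2)/C=C\CCCC(=O)OC | intermediate
23 | methyl (5Z,7S)-7-[(1R,5S)-3-chloro-2-oxo-5-(oct-2-yn-1-yl)-5-[(triethylsilyl)oxy]cyclopent-3-en-1-yl]-7-hydroxyhept-5-enoate | CCCCCC#CC[C@@]1(O[Si](CC)(CC)CC)C=C(Cl)C(=O)[C@@H]1[C@@H](O)/C=C\CCCC(=O)OC | intermediate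
24 | methyl 4-[(2R,3S)-3-{(R)-[(1R,5S)-3-chloro-2-oxo-5-(oct-2-yn-1-yl)-5-[(triethylsilyl)oxy]cyclopent-3-en-1-yl](hydroxy)methyl}oxiran-2-yl]butanoate | CCCCCC#CC[C@@]1(O[Si](CC)(CC)CC)C=C(Cl)C(=O)[C@@H]1[C@@H](O)[C@@H]2O[C@@H]2CCCC(=O)OC | intermediate
25 | methyl (5S,6S,7R)-5-acetoxy-7-[(1R,5S)-3-chloro-2-oxo-5-(oct-2-yn-1-yl)-5-[(triethylsilyl)oxy]cyclopent-3-en-1-yl]-6,7-dihydroxyheptanoate | CCCCCC#CC[C@@]1(O[Si](CC)(CC)CC)C=C(Cl)C(=O)[C@@H]1[C@@H](O)[C@H](O)[C@H](CCCC(=O)OC)OC(C)=O | intermediate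
26 | methyl (5S,6R,7R)-5,6,7-triacetoxy-7-[(1R,5S)-3-chloro-2-oxo-5-(oct-2-yn-1-yl)-5-[(triethylsilyl)oxy]cyclopent-3-en-1-yl]heptanoate | CCCCCC#CC[C@@]1(O[Si](CC)(CC)CC)C=C(Cl)C(=O)[C@@H]1[C@@H](OC(C)=O)[C@H](OC(C)=O)[C@H](CCCC(=O)OC)OC(C)=O | intermediate
27 | methyl (5S,6R,7R)-5,6,7-triacetoxy-7-[(1R,5S)-3-chloro-5-[(2Z)-oct-2-en-1-yl]-2-oxo-5-[(triethylsilyl)oxy]cyclopent-3-en-1-yl]heptanoate | CCCCC/C=C\C[C@@]1(O[Si](CC)(CC)CC)C=C(Cl)C(=O)[C@@H]1[C@@H](OC(C)=O)[C@H](OC(C)=O)[C@H](CCCC(=O)OC)OC(C)=O | intermediate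
28 | punaglandin 2, methyl (5S,6R,7R)-5,6,7-triacetoxy-7-[(1R,5S)-3-chloro-5-hydroxy-5-[(2Z)-oct-2-en-1-yl]-2-oxocyclopent-3-en-1-yl]heptanoate | CCCCC/C=C\C[C@@]1(O)C=C(Cl)C(=O)[C@@H]1[C@@H](OC(C)=O)[C@H](OC(C)=O)[C@H](CCCC(=O)OC)OC(C)=O | target

## Step count and risks

Total steps: 17. Longest linear sequence: 13 steps (steps 1–7 and 12–17, from compound 1); the enal branch (steps 8–11) joins at step 12.

**Step 6.** The base may discriminate poorly between the two enantiotopic CH2 groups, because the two C12 substituents (O–SiEt3 and CH2–alkynyl) differ little in size; silanolate may also be lost by β-elimination from the enolate before it is silylated. Fallback (resolution in place of asymmetric deprotonation): from 10, LDA with in situ TMSCl at −78 °C should give racemic 3-(oct-2-yn-1-yl)-3-[(triethylsilyl)oxy]-1-[(trimethylsilyl)oxy]cyclobut-1-ene F1. Dichlorocarbene addition as in step 7 should pass through racemic 5,5-dichloro-3-(oct-2-yn-1-yl)-3-[(triethylsilyl)oxy]-1-[(trimethylsilyl)oxy]bicyclo[2.1.0]pentane F2 (not isolated) to racemic 2-chloro-4-(oct-2-yn-1-yl)-4-[(triethylsilyl)oxy]cyclopent-2-en-1-one F3. Preparative chromatography on a chiral stationary phase would separate the enantiomers and return the (S)-enantiomer, compound 13.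

**Step 7.** Trichloromethyl anion or tert-butoxide may add to the enone as it forms, a second carbene may add, or the 3-siloxycyclobutene may undergo thermal electrocyclic opening if it warms before cyclopropanation. Fallback (carbon and chlorine introduced separately): from 11, Simmons–Smith cyclopropanation (Et2Zn, CH2I2, 0 °C) should give (3S)-3-(oct-2-yn-1-yl)-3-[(triethylsilyl)oxy]-1-[(trimethylsilyl)oxy]bicyclo[2.1.0]pentane F4. FeCl3 in DMF at 0 °C should open the siloxycyclopropane oxidatively across the central bond to (4S)-3-chloro-4-(oct-2-yn-1-yl)-4-[(triethylsilyl)oxy]cyclopentan-1-one F5. NaOAc in MeOH should eliminate HCl to (4S)-4-(oct-2-yn-1-yl)-4-[(triethylsilyl)oxy]cyclopent-2-en-1-one F6. α-Chlorination of the enone with PhSeCl and pyridine in CH2Cl2 returns compound 13.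

**Step 12.** The Z-enal may isomerize to the E-enal (promoted by amine or Lewis acid) before C–C bond formation, which would later give the wrong C5 configuration; face discrimination of the dienolate at C8 may also be incomplete. Fallback for the geometry problem (E-alkene and syn-dihydroxylation in place of Z-alkene, epoxidation and inversion): cross-metathesis of methyl hex-5-enoate with crotonaldehyde (second-generation ruthenium–NHC benzylidene catalyst) should give methyl (5E)-7-oxohept-5-enoate F7. The same boron aldol, starting from 13 through dienolate 21, should pass through the O-dicyclohexylboryl aldolate F8 (not isolated) to methyl (5E,7S)-7-[(1R,5S)-3-chloro-2-oxo-5-(oct-2-yn-1-yl)-5-[(triethylsilyl)oxy]cyclopent-3-en-1-yl]-7-hydroxyhept-5-enoate F9. Hydroxyl-directed osmylation (OsO4·TMEDA, 1 equiv, CH2Cl2, −78 °C) should add both oxygens syn to O7 and give the osmate(VI) ester–TMEDA complex F10, which aqueous NaHSO3 cleaves to methyl (5S,6R,7R)-7-[(1R,5S)-3-chloro-2-oxo-5-(oct-2-yn-1-yl)-5-[(triethylsilyl)oxy]cyclopent-3-en-1-yl]-5,6,7-trihydroxyheptanoate F11. Peracetylation (Ac2O, pyridine) returns compound 26.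

## Further compounds

F1 | step 6 | racemic 3-(oct-2-yn-1-yl)-3-[(triethylsilyl)oxy]-1-[(trimethylsilyl)oxy]cyclobut-1-ene | CCCCCC#CCC1(O[Si](CC)(CC)CC)C=C(O[Si](C)(C)C)C1
F2 | step 6 | racemic 5,5-dichloro-3-(oct-2-yn-1-yl)-3-[(triethylsilyl)oxy]-1-[(trimethylsilyl)oxy]bicyclo[2.1.0]pentane (not isolated) | CCCCCC#CCC1(O[Si](CC)(CC)CC)C2C(Cl)(Cl)C2(O[Si](C)(C)C)C1
F3 | step 6 | racemic 2-chloro-4-(oct-2-yn-1-yl)-4-[(triethylsilyl)oxy]cyclopent-2-en-1-one | CCCCCC#CCC1(O[Si](CC)(CC)CC)C=C(Cl)C(=O)C1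
F4 | step 7 | (3S)-3-(oct-2-yn-1-yl)-3-[(triethylsilyl)oxy]-1-[(trimethylsilyl)oxy]bicyclo[2.1.0]pentane | CCCCCC#CC[C@@]1(O[Si](CC)(CC)CC)C2CC2(O[Si](C)(C)C)C1
F5 | step 7 | (4S)-3-chloro-4-(oct-2-yn-1-yl)-4-[(triethylsilyl)oxy]cyclopentan-1-one (C3 epimers) | CCCCCC#CC[C@@]1(O[Si](CC)(CC)CC)C(Cl)CC(=O)C1
F6 | step 7 | (4S)-4-(oct-2-yn-1-yl)-4-[(triethylsilyl)oxy]cyclopent-2-en-1-one | CCCCCC#CC[C@@]1(O[Si](CC)(CC)CC)C=CC(=O)C1
F7 | step 12 | methyl (5E)-7-oxohept-5-enoate | O=C/C=C/CCCC(=O)OC
F8 | step 12 | O-dicyclohexylboryl aldolate of F9 (not isolated) | CCCCCC#CC[C@@]1(O[Si](CC)(CC)CC)C=C(Cl)C(=O)[C@@H]1[C@@H](OB(C2CCCCC2)C2CCCCC2)/C=C/CCCC(=O)OC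
F9 | step 12 | methyl (5E,7S)-7-[(1R,5S)-3-chloro-2-oxo-5-(oct-2-yn-1-yl)-5-[(triethylsilyl)oxy]cyclopent-3-en-1-yl]-7-hydroxyhept-5-enoate | CCCCCC#CC[C@@]1(O[Si](CC)(CC)CC)C=C(Cl)C(=O)[C@@H]1[C@@H](O)/C=C/CCCC(=O)OC
F10 | step 12 | cyclic osmate(VI) ester of F11 at O5 and O6, TMEDA complex | CCCCCC#CC[C@@]1(O[Si](CC)(CC)CC)C=C(Cl)C(=O)[C@@H]1[C@@H](O)[C@@H]2O[Os](=O)(=O)O[C@H]2CCCC(=O)OC.CN(C)CCN(C)C
F11 | step 12 | methyl (5S,6R,7R)-7-[(1R,5S)-3-chloro-2-oxo-5-(oct-2-yn-1-yl)-5-[(triethylsilyl)oxy]cyclopent-3-en-1-yl]-5,6,7-trihydroxyheptanoate | CCCCCC#CC[C@@]1(O[Si](CC)(CC)CC)C=C(Cl)C(=O)[C@@H]1[C@@H](O)[C@H](O)[C@H](CCCC(=O)OC)O
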